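**Retrosynthetic overview** (azaphilone numbering: C1, O2, C3, C4, C4a, C5–C8, C8a; side-chain stereocentre = C13)
1. The C5–Cl bond (electrophilic chlorination) and the C7 acetate are removed last, leading back to the 7-hydroxy azaphilone.
2. Key bond C7–O: a [2,3]-sigmatropic oxygen shift inside an aryloxy-iodane (IBX hydroxylative dearomatisation) of a 6,8-dihydroxy-2-benzopyrylium. C7 is not controlled; the two C7 epimers are diastereomers through C13 and are separated.
3. Pyran ring (ring B): gold-catalysed 6-endo-dig cycloisomerisation of an o-alkynylbenzaldehyde, itself from Sonogashira coupling of a bromoresorcinaldehyde with a dienyne.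
4. Dienyne: E-selective Horner–Wadsworth–Emmons and Wittig olefinations back to (S)-2-methylbutan-1-ol, which supplies C13.
5. Ring order: the benzene ring (ring A) is bought; ring B is closed and ring A is dearomatised one after the other in the same flask.

Assumption: the two olefination reagents and the bromoresorcinol used below are taken as catalogue compounds.

**Step 1**
Reactants: 1 (S)-2-methylbutan-1-ol; 2 2-(triphenylphosphoranylidene)propanal
Product: 4 (2E,4S)-2,4-dimethylhex-2-enal, via (S)-2-methylbutanal 3 (not isolated)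
Conditions: TEMPO (1 mol%), KBr (10 mol%), NaOCl (1.1 equiv), NaHCO3, CH2Cl2/H2O, 0 °C; organic layer dried (MgSO4); then 2 (0.9 equiv), PhMe, 80 °C
Reagents that add atoms: none
Why: Anelli TEMPO/NaOCl oxidation gives the configurationally labile aldehyde 3 under buffered, non-enolising conditions, and the formyl-stabilised ylide 2 traps it in an E-selective Wittig olefination, so C13 is carried over unchanged from 1.

**Step 2**
Reactants: 4 (2E,4S)-2,4-dimethylhex-2-enal; 5 diethyl [3-(trimethylsilyl)prop-2-yn-1-yl]phosphonate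
Product: 7 (3E,5E,7S)-5,7-dimethylnona-3,5-dien-1-yne, via silylated dienyne 6 (not isolated)
Conditions: 5 (1.2 equiv), LiN(SiMe3)2, THF, −78 °C; then 4, −78 → 0 °C; then MeOH, K2CO3 (0.2 equiv), rt
Reagents that add atoms: none
Why: Horner–Wadsworth–Emmons olefination of the propargylic phosphonate anion adds 1,2 to the enal and gives the new disubstituted alkene with E selectivity (expected about 15:1), and methanolysis then removes the alkynyl silane in the same flask; C13 is untouched.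

**Step 3**
Reactants: 8 5-bromo-2-methylbenzene-1,3-diol
Product: 10 6-bromo-2,4-dihydroxy-3-methylbenzaldehyde, via aryl iminium chloride 9 (not isolated)
Conditions: POCl3 (1.2 equiv), DMF (1.5 equiv), MeCN, 0 °C → rt; then H2O, 50 °C
Reagents that add atoms: N,N-dimethylformamide, CN(C)C=O; water, O
Why: Vilsmeier–Haack formylation; the two free ring positions of 8 are equivalent and each is ortho/para to both hydroxyls, so a single aldehyde results after hydrolysis of iminium salt 9.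

**Step 4**
Reactants: 10 6-bromo-2,4-dihydroxy-3-methylbenzaldehyde; 7 (3E,5E,7S)-5,7-dimethylnona-3,5-dien-1-yne
Product: 11 2,4-dihydroxy-3-methyl-6-[(3E,5E,7S)-5,7-dimethylnona-3,5-dien-1-yn-1-yl]benzaldehyde
Conditions: PdCl2(PPh3)2 (5 mol%), CuI (10 mol%), Et3N, DMF, 60 °C, argon
Reagents that add atoms: none
Why: Sonogashira coupling; the ortho-formyl group activates the C–Br bond for oxidative addition, the free phenols are tolerated under amine/CuI conditions, and no stereocentre or alkene geometry is affected.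

**Step 5 (key step)**
Reactants: 11 2,4-dihydroxy-3-methyl-6-[(3E,5E,7S)-5,7-dimethylnona-3,5-dien-1-yn-1-yl]benzaldehyde
Product: 15 (7S)-7-hydroxy-7-methyl-3-[(1E,3E,5S)-3,5-dimethylhepta-1,3-dien-1-yl]-6H-isochromene-6,8(7H)-dione, via 2-benzopyrylium trifluoroacetate 12 (not isolated), via aryloxy-iodane 13 (not isolated), via iodosylbenzoate ester 14 (not isolated)
Conditions: Au(OAc)3 (5 mol%), ClCH2CH2Cl/CF3CO2H 10:1, rt, 5 min; then IBX (1.2 equiv), Bu4NI (5 mol%), rt, 1 h; aq. Na2S2O3/NaHCO3; preparative HPLC (achiral silica) to remove the C7 epimer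
Reagents that add atoms: 2-iodoxybenzoic acid (IBX), O=C1OI(=O)(O)c2ccccc12
Why: Trivalent gold triggers 6-endo-dig cycloisomerisation of the formyl oxygen onto the alkyne (ring B, benzopyrylium 12), whose C8 hydroxyl then exchanges onto pentavalent iodine (13) and receives the I=O oxygen at C7 through a suprafacial [2,3]-sigmatropic rearrangement (hydroxylative dearomatisation, 14, hydrolysed on work-up); C13 is ten bonds away and cannot bias the face, so both C7 epimers form (about 1:1, at most about half the material is the wanted one) and are separated as diastereomers.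

**Step 6**
Reactants: 15 (7S)-7-hydroxy-7-methyl-3-[(1E,3E,5S)-3,5-dimethylhepta-1,3-dien-1-yl]-6H-isochromene-6,8(7H)-dione
Product: 16 (7S)-3-[(1E,3E,5S)-3,5-dimethylhepta-1,3-dien-1-yl]-7-methyl-6,8-dioxo-7,8-dihydro-6H-isochromen-7-yl acetate
Conditions: Ac2O, DMAP (0.2 equiv), i-Pr2NEt, CH2Cl2, 0 °C → rt
Reagents that add atoms: acetic anhydride, CC(=O)OC(C)=O
Why: DMAP-catalysed O-acylation of the tertiary C7 alcohol; the C7–O bond is not broken, so the configuration is retained.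

**Step 7**
Reactants: 16 (7S)-3-[(1E,3E,5S)-3,5-dimethylhepta-1,3-dien-1-yl]-7-methyl-6,8-dioxo-7,8-dihydro-6H-isochromen-7-yl acetate
Product: 17 (+)-sclerotiorin, (7R)-5-chloro-3-[(1E,3E,5S)-3,5-dimethylhepta-1,3-dien-1-yl]-7-methyl-6,8-dioxo-7,8-dihydro-6H-isochromen-7-yl acetate
Conditions: NCS (1.1 equiv), MeCN/AcOH 10:1, rt, dark
Reagents that add atoms: N-chlorosuccinimide, O=C1CCC(=O)N1Cl
Why: Electrophilic chlorination (addition–deprotonation) at C5, the nucleophilic terminus of the O2–C3=C4–C4a=C5 dienol ether and far more electron-rich than the acceptor-conjugated side-chain diene; no stereocentre is touched, and the C7 descriptor changes from S to R only because chlorine raises the CIP rank of C6.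

**Compound list**
1 | (S)-2-methylbutan-1-ol | CC[C@H](C)CO | starting material
2 | 2-(triphenylphosphoranylidene)propanal | CC(C=O)=P(c1ccccc1)(c1ccccc1)c1ccccc1 | starting material
3 | (S)-2-methylbutanal | CC[C@H](C)C=O | intermediate (not isolated)
4 | (2E,4S)-2,4-dimethylhex-2-enal | CC[C@H](C)/C=C(C)/C=O | intermediate
5 | diethyl [3-(trimethylsilyl)prop-2-yn-1-yl]phosphonate | CCOP(=O)(CC#C[Si](C)(C)C)OCC | starting material
6 | trimethyl[(3E,5E,7S)-5,7-dimethylnona-3,5-dien-1-yn-1-yl]silane | CC[C@H](C)/C=C(C)/C=C/C#C[Si](C)(C)C | intermediate (not isolated)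
7 | (3E,5E,7S)-5,7-dimethylnona-3,5-dien-1-yne | CC[C@H](C)/C=C(C)/C=C/C#C | intermediate
8 | 5-bromo-2-methylbenzene-1,3-diol | Cc1c(O)cc(Br)cc1O | starting material
9 | N-[(6-bromo-2,4-dihydroxy-3-methylphenyl)methylidene]-N-methylmethanaminium chloride | C[N+](C)=Cc1c(Br)cc(O)c(C)c1O.[Cl-] | intermediate (not isolated)
10 | 6-bromo-2,4-dihydroxy-3-methylbenzaldehyde | O=Cc1c(Br)cc(O)c(C)c1O | intermediate
11 | 2,4-dihydroxy-3-methyl-6-[(3E,5E,7S)-5,7-dimethylnona-3,5-dien-1-yn-1-yl]benzaldehyde | CC[C@H](C)/C=C(C)/C=C/C#Cc1cc(O)c(C)c(O)c1C=O | intermediate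
12 | 6,8-dihydroxy-7-methyl-3-[(1E,3E,5S)-3,5-dimethylhepta-1,3-dien-1-yl]isochromenylium (2-benzopyrylium) trifluoroacetate | CC[C@H](C)/C=C(C)/C=C/c1cc2cc(O)c(C)c(O)c2c[o+]1.[O-]C(=O)C(F)(F)F | intermediate (not isolated)
13 | 1-({7-methyl-6-oxo-3-[(1E,3E,5S)-3,5-dimethylhepta-1,3-dien-1-yl]-6H-isochromen-8-yl}oxy)-1λ5,2-benziodoxole-1,3-dione (IBX with its I–OH replaced by O8 of the neutral 6-oxo form of 12) | CC[C@H](C)/C=C(C)/C=C/C1=CC2=CC(=O)C(C)=C(OI3(=O)OC(=O)c4ccccc34)C2=CO1 | intermediate (not isolated)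
14 | 1-({(7S)-7-methyl-6,8-dioxo-3-[(1E,3E,5S)-3,5-dimethylhepta-1,3-dien-1-yl]-7,8-dihydro-6H-isochromen-7-yl}oxy)-1,2-benziodoxol-3(1H)-one (2-iodosylbenzoate ester of 15 through O7) | CC[C@H](C)/C=C(C)/C=C/C1=CC2=CC(=O)[C@](C)(OI3OC(=O)c4ccccc34)C(=O)C2=CO1 | intermediate (not isolated)
15 | (7S)-7-hydroxy-7-methyl-3-[(1E,3E,5S)-3,5-dimethylhepta-1,3-dien-1-yl]-6H-isochromene-6,8(7H)-dione | CC[C@H](C)/C=C(C)/C=C/C1=CC2=CC(=O)[C@](C)(O)C(=O)C2=CO1 | intermediate
16 | (7S)-3-[(1E,3E,5S)-3,5-dimethylhepta-1,3-dien-1-yl]-7-methyl-6,8-dioxo-7,8-dihydro-6H-isochromen-7-yl acetate (deschlorosclerotiorin; same spatial arrangement at C7 as the target) | CC[C@H](C)/C=C(C)/C=C/C1=CC2=CC(=O)[C@](C)(OC(C)=O)C(=O)C2=CO1 | intermediate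
17 | (+)-sclerotiorin, (7R)-5-chloro-3-[(1E,3E,5S)-3,5-dimethylhepta-1,3-dien-1-yl]-7-methyl-6,8-dioxo-7,8-dihydro-6H-isochromen-7-yl acetate | CC[C@H](C)/C=C(C)/C=C/C1=CC2=C(Cl)C(=O)[C@](C)(OC(C)=O)C(=O)C2=CO1 | target

**Step count**
Total: 7 steps. Longest linear sequence: 6 steps (1 → 4 → 7 → 11 → 15 → 16 → 17; steps 1, 2, 4, 5, 6, 7).

**Three steps most likely to fail, with fallbacks**

Step 5. The weakest point is freeing 15 from its C7 epimer, since the two differ only by a remote centre and may not resolve on silica; the brief TFA exposure of the dienyl chain is a lesser concern. The fallback sets out from 11 and comes back to the route at 17. The gold/IBX sequence is run as before but worked up without HPLC, so that 12, 13 and 14 are accompanied by the C7-epimeric (7R)-iodosylbenzoate ester F1, and the crude product is a roughly 1:1 mixture of 15 and the (7R)-alcohol F2. The mixture is acetylated (16 plus the (7R)-acetate F3) and chlorinated (17 plus 7-epi-sclerotiorin F4). The separation is thereby moved to the final, crystalline stage, where 17 is purified by fractional crystallisation from ethanol or by reversed-phase HPLC.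

Step 2. The E/Z ratio of the new alkene, the ambident propargyl/allenyl phosphonate anion and the volatility of 7 are the concerns. The fallback sets out from 4 and comes back at 6. Takai olefination (CHI3, CrCl2, THF, 0 °C) converts 4 into (1E,3E,5S)-1-iodo-3,5-dimethylhepta-1,3-diene F5 with high E selectivity. Sonogashira coupling of F5 with ethynyltrimethylsilane (PdCl2(PPh3)2, CuI, Et3N, rt) then gives 6, which is desilylated as before to 7.

Step 7. NCS could attack the trisubstituted side-chain diene or over-chlorinate. The fallback sets out from 10 and comes back at 17, placing the chlorine on the arene before any sensitive group is present. Compound 10 is chlorinated (NCS, MeCN, rt) at its only free ring position to give 2-bromo-3-chloro-4,6-dihydroxy-5-methylbenzaldehyde F6. Sonogashira coupling with 7 gives the chlorinated alkynylbenzaldehyde F7. The gold/IBX sequence then runs through the 5-chloro-2-benzopyrylium trifluoroacetate F8, the chlorinated aryloxy-iodane F9, the (7R)-iodosylbenzoate ester F10 and its (7S) epimer F11, to the (7R)-5-chloro alcohol F12 and its (7S) epimer F13, which are separated as in step 5. Acetylation of F12 under the step 6 conditions gives 17 directly.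

**Further compounds**
F1 | step 5 | 1-({(7R)-7-methyl-6,8-dioxo-3-[(1E,3E,5S)-3,5-dimethylhepta-1,3-dien-1-yl]-7,8-dihydro-6H-isochromen-7-yl}oxy)-1,2-benziodoxol-3(1H)-one (C7 epimer of 14) | CC[C@H](C)/C=C(C)/C=C/C1=CC2=CC(=O)[C@@](C)(OI3OC(=O)c4ccccc34)C(=O)C2=CO1
F2 | step 5 | (7R)-7-hydroxy-7-methyl-3-[(1E,3E,5S)-3,5-dimethylhepta-1,3-dien-1-yl]-6H-isochromene-6,8(7H)-dione (C7 epimer of 15) | CC[C@H](C)/C=C(C)/C=C/C1=CC2=CC(=O)[C@@](C)(O)C(=O)C2=CO1
F3 | step 5 | (7R)-3-[(1E,3E,5S)-3,5-dimethylhepta-1,3-dien-1-yl]-7-methyl-6,8-dioxo-7,8-dihydro-6H-isochromen-7-yl acetate (C7 epimer of 16) | CC[C@H](C)/C=C(C)/C=C/C1=CC2=CC(=O)[C@@](C)(OC(C)=O)C(=O)C2=CO1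
F4 | step 5 | 7-epi-sclerotiorin, (7S)-5-chloro-3-[(1E,3E,5S)-3,5-dimethylhepta-1,3-dien-1-yl]-7-methyl-6,8-dioxo-7,8-dihydro-6H-isochromen-7-yl acetate | CC[C@H](C)/C=C(C)/C=C/C1=CC2=C(Cl)C(=O)[C@@](C)(OC(C)=O)C(=O)C2=CO1
F5 | step 2 | (1E,3E,5S)-1-iodo-3,5-dimethylhepta-1,3-diene | CC[C@H](C)/C=C(C)/C=C/I
F6 | step 7 | 2-bromo-3-chloro-4,6-dihydroxy-5-methylbenzaldehyde | O=Cc1c(Br)c(Cl)c(O)c(C)c1O
F7 | step 7 | 3-chloro-2-[(3E,5E,7S)-5,7-dimethylnona-3,5-dien-1-yn-1-yl]-4,6-dihydroxy-5-methylbenzaldehyde | CC[C@H](C)/C=C(C)/C=C/C#Cc1c(Cl)c(O)c(C)c(O)c1C=O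
F8 | step 7 | 5-chloro-6,8-dihydroxy-7-methyl-3-[(1E,3E,5S)-3,5-dimethylhepta-1,3-dien-1-yl]isochromenylium trifluoroacetate | CC[C@H](C)/C=C(C)/C=C/c1cc2c(Cl)c(O)c(C)c(O)c2c[o+]1.[O-]C(=O)C(F)(F)F
F9 | step 7 | 1-({5-chloro-7-methyl-6-oxo-3-[(1E,3E,5S)-3,5-dimethylhepta-1,3-dien-1-yl]-6H-isochromen-8-yl}oxy)-1λ5,2-benziodoxole-1,3-dione | CC[C@H](C)/C=C(C)/C=C/C1=CC2=C(Cl)C(=O)C(C)=C(OI3(=O)OC(=O)c4ccccc34)C2=CO1
F10 | step 7 | 1-({(7R)-5-chloro-7-methyl-6,8-dioxo-3-[(1E,3E,5S)-3,5-dimethylhepta-1,3-dien-1-yl]-7,8-dihydro-6H-isochromen-7-yl}oxy)-1,2-benziodoxol-3(1H)-one | CC[C@H](C)/C=C(C)/C=C/C1=CC2=C(Cl)C(=O)[C@](C)(OI3OC(=O)c4ccccc34)C(=O)C2=CO1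
F11 | step 7 | 1-({(7S)-5-chloro-7-methyl-6,8-dioxo-3-[(1E,3E,5S)-3,5-dimethylhepta-1,3-dien-1-yl]-7,8-dihydro-6H-isochromen-7-yl}oxy)-1,2-benziodoxol-3(1H)-one | CC[C@H](C)/C=C(C)/C=C/C1=CC2=C(Cl)C(=O)[C@@](C)(OI3OC(=O)c4ccccc34)C(=O)C2=CO1
F12 | step 7 | (7R)-5-chloro-7-hydroxy-7-methyl-3-[(1E,3E,5S)-3,5-dimethylhepta-1,3-dien-1-yl]-6H-isochromene-6,8(7H)-dione (7-deacetylsclerotiorin) | CC[C@H](C)/C=C(C)/C=C/C1=CC2=C(Cl)C(=O)[C@](C)(O)C(=O)C2=CO1
F13 | step 7 | (7S)-5-chloro-7-hydroxy-7-methyl-3-[(1E,3E,5S)-3,5-dimethylhepta-1,3-dien-1-yl]-6H-isochromene-6,8(7H)-dione | CC[C@H](C)/C=C(C)/C=C/C1=CC2=C(Cl)C(=O)[C@@](C)(O)C(=O)C2=CO1
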